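**Plan**

- Locants follow the target's bicyclo[3.3.1]nonane numbering: C1 (benzoyl bridgehead), C2 (OMe), C3, C4 (C=O), C5 (prenyl bridgehead), C6H2, C7, C8 (CMe2), C9 (bridging C=O), and C10–C13 for the C7 side chain. Ring A is C1–C2–C3–C4–C5–C9 and ring B is C1–C8–C7–C6–C5–C9.
- Retrosynthetic cuts, in order: the acetate; C10–C11 (sp3–sp2 coupling); O2–CH3; then C5–C6 and C8–C1 together, which returns ring A as the flat arene clusiaphenone B and C6–C7–C8 as 2-(bromomethyl)-3-methylbut-2-enal.
- Enabling feature: ring A is a masked, fully substituted acylphloroglucinol whose carbons C5 and C1, 1,3-related across the C9 oxygen, are nucleophiles, while C6 (CH2) and C8 (CMe2) are the two electrophilic ends of an enal. C7 carries a temporary formyl carbon (C10), which C3 captures as a temporary cage ring (an adamantane) and which later becomes the first side-chain carbon.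
- Forward order: arene; ring B (C5–C6 by alkylative dearomatization, C8–C1 on acidification of the same flask) together with the cage ring; cage opened with O4 silylated; O2 methylated with loss of silicon; CHO to CH2Br; C10–C11 coupling; acetate.
- Stereochemistry: C5 is set by a chiral ammonium catalyst in the dearomatizing alkylation. C1 and C7 (endo) are relayed from C5 in the same operation. The E alkene comes from syn-carboalumination and is retained in the coupling.

Key step: step 5

Assumption: the cinchonidinium salt named in step 5 is taken to deliver the (5S) series drawn; if the opposite sense is found, its cinchoninium pseudoenantiomer is used with no other change. The C10 carbinol configuration of 10 is the expected one and is erased in step 6.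

**Route**

Step 1
Reactants: 1 2,4,6-trihydroxybenzophenone; 2 prenyl bromide
Product: 3 clusiaphenone B (2,4,6-trihydroxy-3,5-bis(3-methylbut-2-enyl)benzophenone)
Conditions: 2 (2.2 equiv), aq. KOH, 0 °C
Reagents that add atoms: none
Why: Double C-prenylation of the phloroglucinol phenoxide (Friedel–Crafts-type C-alkylation), in which aqueous base favours C- over O-alkylation at the two free ring carbons and no stereocenter is formed.

Step 2
Reactants: 4 diethyl 2-(propan-2-ylidene)malonate
Product: 5 2-(propan-2-ylidene)propane-1,3-diol
Conditions: i-Bu2AlH (4.5 equiv), CH2Cl2, −78 to 0 °C; aq. potassium sodium tartrate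
Reagents that add atoms: none
Why: Ester reduction by 1,2-hydride delivery to both esters, with the fully substituted β-carbon disfavouring conjugate reduction.

Step 3
Reactants: 5 2-(propan-2-ylidene)propane-1,3-diol
Product: 6 2-(hydroxymethyl)-3-methylbut-2-enal
Conditions: MnO2 (activated), CH2Cl2, 20 °C, stopped at mono-oxidation
Reagents that add atoms: none
Why: MnO2 oxidation of an allylic alcohol, which should stop at the mono-aldehyde because the remaining hydroxymethyl group then sits on an electron-poor enal and is oxidized more slowly.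

Step 4
Reactants: 6 2-(hydroxymethyl)-3-methylbut-2-enal
Product: 7 2-(bromomethyl)-3-methylbut-2-enal
Conditions: PBr3 (0.4 equiv), Et2O, −10 °C
Reagents that add atoms: phosphorus tribromide, BrP(Br)Br
Why: PBr3 bromination of the primary allylic alcohol (SN2 on the phosphite ester), with the enal left untouched at low temperature.

Step 5
Reactants: 3 clusiaphenone B; 7 2-(bromomethyl)-3-methylbut-2-enal
Product: 10 adamantane alcohol (1-benzoyl-10-hydroxy-8,8-dimethyl-3,5-bis(3-methylbut-2-enyl)adamantane-2,4,9-trione; configuration at C1/C5/C7 as in the target), via dearomatized enal 8 (not isolated), via enol aldehyde 9 (not isolated)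
Conditions: 7 (1.2 equiv), O-allyl-N-(9-anthracenylmethyl)cinchonidinium bromide (0.2 equiv), CsOH·H2O (2.1 equiv), CH2Cl2, −50 °C; then THF, conc. aq. HCl, −50 to 20 °C (same flask)
Reagents that add atoms: none
Why: Within the ion pair with the chiral ammonium ion the caesium phenoxide of 3 should be C-alkylated by the primary allylic bromide at one of its two homotopic prenyl-bearing carbons (C5; SN2, dearomatization) to give 8, which the limited charge of base holds as its sluggish triketonate; on acidification the protonated β,β-dimethyl enal, with tertiary cation character at C8, is attacked by the enol carbon C1 (Michael addition, giving 9), and the C3 enol then adds to the protonated aldehyde carbon C10 (aldol) to give cage 10. The closest known reaction types are the Cinchona-derived phase-transfer-catalysed enantioselective alkylative dearomatization of diprenylated acylphloroglucinols and the acid-mediated cyclization of the dearomatized enals so formed to 1-acyl hydroxyadamantanes. Ring B closes in a 6-(enolendo)-endo-trig Michael mode and the temporary cage ring in a 6-(enolendo)-exo-trig aldol mode. C5 is set by the catalyst; C1 follows from C5 because the three-carbon bridge can reach C1 only on the face of ring A that carries C6; C7 becomes endo because its epimers interconvert through the aldehyde enol and only the endo aldehyde can reach C3; C3 and C10 are temporary centres fixed by the cage. The step needs C- over O-alkylation (soft allylic bromide, tight ion pair in CH2Cl2), first attack at a prenyl-bearing carbon rather than at C1 (these are the more nucleophilic ring positions), and closure at C1 rather than C3 in the Michael event. The last is why the closure is run under acid and not left to the base, under which the alkyl-bearing C3 of the enolate would be expected to add instead: the acid-mediated Michael step is reversible, and only the C1 adduct keeps the strongly nucleophilic vinylogous-acid carbon C3 free for the aldol closure that removes it from the equilibrium, whereas a C3 adduct could close only through the poorly nucleophilic triketone carbon C1 to a retro-aldol-prone cage.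

Step 6
Reactants: 10 adamantane alcohol
Product: 12 O4-silyl aldehyde (1-benzoyl-8,8-dimethyl-3,5-bis(3-methylbut-2-enyl)-2,9-dioxo-4-(triisopropylsilyloxy)bicyclo[3.3.1]non-3-ene-7-carbaldehyde; CHO endo), via potassium diketonate 11 (not isolated)
Conditions: KN(SiMe3)2 (1.0 equiv), THF, −78 to −40 °C; then i-Pr3SiOSO2CF3 (1.05 equiv), −78 °C
Reagents that add atoms: triisopropylsilyl triflate, CC(C)[Si](OS(=O)(=O)C(F)(F)F)(C(C)C)C(C)C
Why: Retro-aldol fragmentation with enolate trapping: the potassium alkoxide of 10 should open to the far more stabilized diketonate 11 and free the endo aldehyde with C7 unchanged (the diketonate is too weak a base to enolize it), and the bulky silyl triflate should take the less hindered O4 (next to C5 and the C6 methylene) rather than O2, which is screened by the C1 benzoyl and C8 gem-dimethyl groups.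

Step 7
Reactants: 12 O4-silyl aldehyde
Product: 14 O2-methyl aldehyde (1-benzoyl-2-methoxy-8,8-dimethyl-3,5-bis(3-methylbut-2-enyl)-4,9-dioxobicyclo[3.3.1]non-2-ene-7-carbaldehyde; CHO endo), via silyloxyallyl cation triflate 13 (not isolated)
Conditions: MeOSO2CF3 (1.5 equiv), 2,6-di-tert-butyl-4-methylpyridine, CH2Cl2, 0 to 20 °C; then CsF, MeCN, 0 °C
Reagents that add atoms: methyl triflate, COS(=O)(=O)C(F)(F)F
Why: Proposed new method: methyl triflate should alkylate the only basic oxygen of the push–pull system, the C2 carbonyl oxygen of vinylogous silyl ester 12 (C3 is fully substituted and hard alkylating agents attack oxygen), to give the 2-methoxy-4-silyloxyallyl cation 13, from which fluoride removes silicon so that methyl ends on O2 and the carbonyl on C4, the reverse of what direct methylation of the hindered enol would favour; the closest known reaction types are O-alkylation of vinylogous esters and 4-hydroxy-2-pyranones on the carbonyl oxygen by methyl triflate or trialkyloxonium salts, and fluoride cleavage of silyl enol ethers.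

Step 8
Reactants: 14 O2-methyl aldehyde
Product: 15 primary alcohol (1-benzoyl-7-(hydroxymethyl)-2-methoxy-8,8-dimethyl-3,5-bis(3-methylbut-2-enyl)bicyclo[3.3.1]non-2-ene-4,9-dione; CH2OH endo)
Conditions: NaBH4, THF/EtOH, −40 °C
Reagents that add atoms: none
Why: Chemoselective borohydride reduction, in which the aldehyde should react far faster than the hindered C9 and benzoyl ketones and the vinylogous ester; after it C7 can no longer epimerize.

Step 9
Reactants: 15 primary alcohol
Product: 16 primary bromide (1-benzoyl-7-(bromomethyl)-2-methoxy-8,8-dimethyl-3,5-bis(3-methylbut-2-enyl)bicyclo[3.3.1]non-2-ene-4,9-dione; CH2Br endo)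
Conditions: CBr4, PPh3, CH2Cl2, 0 °C; used without storage
Reagents that add atoms: carbon tetrabromide, BrC(Br)(Br)Br
Why: Appel bromination (SN2 at the primary carbon via the alkoxyphosphonium salt) under neutral conditions that leave the enol ether and prenyl groups alone, with C7 not involved.

Step 10
Reactants: 17 propargyl alcohol
Product: 19 (E)-3-bromo-2-methylprop-2-en-1-ol, via alkenylalane 18 (not isolated)
Conditions: AlMe3 (3 equiv), (C5H5)2ZrCl2 (0.25 equiv), CH2Cl2, 0 to 20 °C; then N-bromosuccinimide, THF, −30 °C
Reagents that add atoms: trimethylaluminium, C[Al](C)C; N-bromosuccinimide, O=C1CCC(=O)N1Br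
Why: Negishi carboalumination adds methyl and aluminium syn across the alkyne, and bromodealumination with retention should then give the E bromide.

Step 11
Reactants: 16 primary bromide; 19 (E)-3-bromo-2-methylprop-2-en-1-ol
Product: 20 allylic alcohol (1-benzoyl-7-[(E)-4-hydroxy-3-methylbut-2-enyl]-2-methoxy-8,8-dimethyl-3,5-bis(3-methylbut-2-enyl)bicyclo[3.3.1]non-2-ene-4,9-dione; side chain endo)
Conditions: NiBr2(MeOCH2CH2OMe) (10 mol %), 4,4′-di-tert-butyl-2,2′-bipyridine (10 mol %), NaI (0.25 equiv), Mn powder (2 equiv), N,N-dimethylacetamide, 25 °C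
Reagents that add atoms: none
Why: Nickel-catalysed reductive cross-electrophile coupling, in which the alkenyl bromide adds oxidatively to low-valent nickel with retention of geometry and the primary alkyl bromide enters as a radical, so C10–C11 forms without a basic organometallic reagent and the ketones, enol ether and free hydroxyl should be tolerated.

Step 12
Reactants: 20 allylic alcohol
Product: 21 target, [(E)-4-[(1R,5S,7S)-1-benzoyl-2-methoxy-8,8-dimethyl-3,5-bis(3-methylbut-2-enyl)-4,9-dioxobicyclo[3.3.1]non-2-en-7-yl]-2-methylbut-2-enyl] acetate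
Conditions: Ac2O, pyridine, DMAP (cat.), CH2Cl2, 0 °C
Reagents that add atoms: acetic anhydride, CC(=O)OC(C)=O
Why: DMAP-catalysed acylation of the only hydroxyl group, a primary allylic alcohol.

**Compound list**

1 | 2,4,6-trihydroxybenzophenone | O=C(c1ccccc1)c1c(O)cc(O)cc1O | starting material
2 | prenyl bromide (1-bromo-3-methylbut-2-ene) | CC(C)=CCBr | starting material
3 | clusiaphenone B, 2,4,6-trihydroxy-3,5-bis(3-methylbut-2-enyl)benzophenone | O=C(c1ccccc1)c1c(O)c(CC=C(C)C)c(O)c(CC=C(C)C)c1O | intermediate
4 | diethyl 2-(propan-2-ylidene)malonate | CCOC(=O)C(=C(C)C)C(=O)OCC | starting material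
5 | 2-(propan-2-ylidene)propane-1,3-diol | CC(C)=C(CO)CO | intermediate
6 | 2-(hydroxymethyl)-3-methylbut-2-enal | CC(C)=C(CO)C=O | intermediate
7 | 2-(bromomethyl)-3-methylbut-2-enal | CC(C)=C(CBr)C=O | intermediate
8 | dearomatized enal (not isolated), 4-benzoyl-3,5-dihydroxy-6-(2-formyl-3-methylbut-2-enyl)-2,6-bis(3-methylbut-2-enyl)cyclohexa-2,4-dien-1-one, quaternary carbon configured as C5 of 21 | OC1=C(CC=C(C)C)C(=O)[C@](CC=C(C)C)(CC(C=O)=C(C)C)C(O)=C1C(=O)c1ccccc1 | intermediate
9 | enol aldehyde (not isolated), 1-benzoyl-2-hydroxy-8,8-dimethyl-3,5-bis(3-methylbut-2-enyl)-4,9-dioxobicyclo[3.3.1]non-2-ene-7-carbaldehyde, CHO endo (cis to the C2–C4 bridge), C1, C5, C7 as in 21 | OC1=C(CC=C(C)C)C(=O)[C@]2(CC=C(C)C)C[C@H](C=O)C(C)(C)[C@@]1(C(=O)c1ccccc1)C2=O | intermediate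
10 | adamantane alcohol, 1-benzoyl-10-hydroxy-8,8-dimethyl-3,5-bis(3-methylbut-2-enyl)adamantane-2,4,9-trione, C1, C5, C7 as in 21, C10 hydroxyl on the side of C4 and C6 | O=C1[C@@]3(CC=C(C)C)C(=O)[C@]2(CC=C(C)C)C[C@H]([C@@H]3O)C(C)(C)[C@@]1(C(=O)c1ccccc1)C2=O | intermediate
11 | potassium diketonate (not isolated), potassium salt of the C2–C3–C4 enolate of the ring-opened 7-endo aldehyde | [K+].[O-]C1=C(CC=C(C)C)C(=O)[C@]2(CC=C(C)C)C[C@H](C=O)C(C)(C)[C@@]1(C(=O)c1ccccc1)C2=O | intermediate
12 | O4-silyl aldehyde, 1-benzoyl-8,8-dimethyl-3,5-bis(3-methylbut-2-enyl)-2,9-dioxo-4-(triisopropylsilyloxy)bicyclo[3.3.1]non-3-ene-7-carbaldehyde, CHO endo | O=C1C(CC=C(C)C)=C(O[Si](C(C)C)(C(C)C)C(C)C)[C@]2(CC=C(C)C)C[C@H](C=O)C(C)(C)[C@@]1(C(=O)c1ccccc1)C2=O | intermediate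
13 | silyloxyallyl cation triflate (not isolated), the O2-methylated form of 12 (2-methoxy-4-triisopropylsilyloxy allyl cation across C2–C3–C4) | COC1=C(CC=C(C)C)C(=[O+][Si](C(C)C)(C(C)C)C(C)C)[C@]2(CC=C(C)C)C[C@H](C=O)C(C)(C)[C@@]1(C(=O)c1ccccc1)C2=O.[O-]S(=O)(=O)C(F)(F)F | intermediate
14 | O2-methyl aldehyde, 1-benzoyl-2-methoxy-8,8-dimethyl-3,5-bis(3-methylbut-2-enyl)-4,9-dioxobicyclo[3.3.1]non-2-ene-7-carbaldehyde, CHO endo | COC1=C(CC=C(C)C)C(=O)[C@]2(CC=C(C)C)C[C@H](C=O)C(C)(C)[C@@]1(C(=O)c1ccccc1)C2=O | intermediate
15 | primary alcohol, 7-(hydroxymethyl) analogue of 14 | COC1=C(CC=C(C)C)C(=O)[C@]2(CC=C(C)C)C[C@H](CO)C(C)(C)[C@@]1(C(=O)c1ccccc1)C2=O | intermediate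
16 | primary bromide, 7-(bromomethyl) analogue of 14 | COC1=C(CC=C(C)C)C(=O)[C@]2(CC=C(C)C)C[C@H](CBr)C(C)(C)[C@@]1(C(=O)c1ccccc1)C2=O | intermediate
17 | propargyl alcohol | C#CCO | starting material
18 | alkenylalane (not isolated), dimethyl[(E)-3-(dimethylalumanyloxy)-2-methylprop-1-enyl]alumane | C[Al](C)/C=C(\C)CO[Al](C)C | intermediate
19 | (E)-3-bromo-2-methylprop-2-en-1-ol | Br/C=C(\C)CO | intermediate
20 | allylic alcohol, 7-[(E)-4-hydroxy-3-methylbut-2-enyl] compound, side chain endo | COC1=C(CC=C(C)C)C(=O)[C@]2(CC=C(C)C)C[C@H](C/C=C(\C)CO)C(C)(C)[C@@]1(C(=O)c1ccccc1)C2=O | intermediate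
21 | [(E)-4-[(1R,5S,7S)-1-benzoyl-2-methoxy-8,8-dimethyl-3,5-bis(3-methylbut-2-enyl)-4,9-dioxobicyclo[3.3.1]non-2-en-7-yl]-2-methylbut-2-enyl] acetate | COC1=C(CC=C(C)C)C(=O)[C@]2(CC=C(C)C)C[C@H](C/C=C(\C)COC(C)=O)C(C)(C)[C@@]1(C(=O)c1ccccc1)C2=O | target

**Count and risks**

Total step count: 12. Longest linear sequence: 10 steps (steps 2, 3, 4, 5, 6, 7, 8, 9, 11, 12, starting from 4).

Steps most likely to fail:

1. Step 7 (the step proposed as new). O-methylation at the screened C2 carbonyl oxygen may be too slow, silicon may be lost before methylation, or the cation may be intercepted by the neighbouring aldehyde. The fallback sets out from 10 and returns at 14. Compound 10 is stirred with Me3SiCHN2 and a catalytic amine in toluene/MeOH, so that the small equilibrium amount of enol aldehyde 9 is methylated as a vinylogous acid. This should give 14 together with the O4-methyl regioisomer F1, without site selectivity. The two are separated, and F1 is returned to 10 by SN2 demethylation with LiCl in DMSO followed by spontaneous aldol reclosure.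

2. Step 5. Enantioselection in the ion pair may be poor, O-alkylation may compete, base-mediated closure at C3 may begin before the acid is added, or the acid stage may stall at a reversible O-cyclized pyran. The fallback sets out from 3 and 7 and returns at 10. The alkylation is run without a chiral catalyst (LiN(SiMe3)2, THF, 0 °C), where the lithium enolate of the dearomatized enal does not cyclize, and the mixture is then acidified (conc. aq. HCl, THF) to give racemic cage alcohol. The mirror-image adamantane alcohol F2 is removed by preparative chromatography on a chiral stationary phase.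

3. Step 11. Radical generation at the β-branched bromide may be slow, C10 may simply be reduced, or the vinylogous ester oxygen may alkylate intramolecularly at C10 (also a risk while 16 is handled). The fallback sets out from 14 and returns at 20, bypassing 15 and 16. Bromide 19 is silylated (t-BuMe2SiCl, imidazole) to the silyl ether F3. F3 is converted to the alkenylcerium reagent (t-BuLi, then CeCl3, THF, −78 °C) and added to aldehyde 14 to give the C10 allylic alcohol F4 (C10 epimers, both usable). F4 is converted to the methyl carbonate F5 (ClCO2Me, pyridine). Hydrogenolysis of F5 with Pd(PPh3)4 and Bu3SnH should deliver hydride to the less substituted C10 terminus of the allyl intermediate and give the deoxygenated silyl ether F6. Et3N·3HF then frees 20.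

Further compounds
F1 | step 7 | O4-methyl regioisomer of 14, 1-benzoyl-4-methoxy-8,8-dimethyl-3,5-bis(3-methylbut-2-enyl)-2,9-dioxobicyclo[3.3.1]non-3-ene-7-carbaldehyde | O=C1C(CC=C(C)C)=C(OC)[C@]2(CC=C(C)C)C[C@H](C=O)C(C)(C)[C@@]1(C(=O)c1ccccc1)C2=O
F2 | step 5 | mirror-image adamantane alcohol (enantiomer of 10) | O=C1[C@]3(CC=C(C)C)C(=O)[C@@]2(CC=C(C)C)C[C@@H]([C@H]3O)C(C)(C)[C@]1(C(=O)c1ccccc1)C2=O
F3 | step 11 | [(E)-3-bromo-2-methylallyloxy](tert-butyl)dimethylsilane | Br/C=C(\C)CO[Si](C)(C)C(C)(C)C
F4 | step 11 | C10 allylic alcohol, 7-[(E)-4-(tert-butyldimethylsilyloxy)-1-hydroxy-3-methylbut-2-enyl] analogue of 14 (C10 epimers) | COC1=C(CC=C(C)C)C(=O)[C@]2(CC=C(C)C)C[C@H](C(O)/C=C(\C)CO[Si](C)(C)C(C)(C)C)C(C)(C)[C@@]1(C(=O)c1ccccc1)C2=O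
F5 | step 11 | methyl carbonate of F4 | COC(=O)OC(/C=C(\C)CO[Si](C)(C)C(C)(C)C)[C@H]1C[C@@]2(CC=C(C)C)C(=O)C(CC=C(C)C)=C(OC)[C@](C(=O)c3ccccc3)(C2=O)C1(C)C
F6 | step 11 | tert-butyldimethylsilyl ether of 20 | COC1=C(CC=C(C)C)C(=O)[C@]2(CC=C(C)C)C[C@H](C/C=C(\C)CO[Si](C)(C)C(C)(C)C)C(C)(C)[C@@]1(C(=O)c1ccccc1)C2=O
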